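## Analysis of the target

Locants used here: C1–C6 for the cyclohexene (C1 is the aryl-bearing methine, C2=C3 the alkene with the methyl on C3, C6 the quaternary carbon); A-locants for the 7-methoxycoumarin bonded through A6 to C1; B-locants for the 7-methoxycoumarin bonded through B8 to the bridge.

- The target joins two 7-methoxycoumarins through a 3,6-dimethylcyclohex-2-ene. Coumarin A sits directly on C1, and coumarin B is tied to the quaternary C6 by an (E)-ethenyl bridge.
- C1 and C6 are adjacent stereocentres, both R. The aryl group on C1 and the styryl arm on C6 are cis, and the C6 methyl is trans to the aryl group.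
- C1–H is both benzylic and allylic and lies next to a trisubstituted alkene that can migrate under acid. Both lactones open with nucleophilic base and are Michael acceptors.
- The coumarins and the styrene absorb in the near UV, so any light-driven step must come before they are present. The C6 alkenyl arm and C2=C3 form a 1,5-diene that could undergo Cope rearrangement at high temperature.
- The difficulty is twofold: an all-carbon quaternary centre next to a tertiary one in fixed relative and absolute configuration, and a hindered C1–A6 bond to an arene whose two oxygens must end up different (A7 as methyl ether, A8a as lactone oxygen).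
- The strategy rests on ring A (A4a, A5, A6, A7, A8, A8a). Seen from C1 it is a 4-substituted resorcinol, with the A7 oxygen ortho and the A8a oxygen para to A6. A vinylketene made from a diazo enone on C1 gives exactly this pattern on benzannulation with a siloxyalkyne, with the two oxygens already differentiated.
- The cyclohexene itself is a Diels–Alder adduct: C2=C3 comes from the centre of a 1,3-disubstituted diene and C5–C6 from a 2-methyl enal.

## Retrosynthetic reasoning

**Ethenyl bridge.** Target 33 is cut at the C=C between C6 and B8 into aldehyde 27 and phosphonate 32. This is the only bond that joins two large halves, the aldehyde on C6 has no α-hydrogen, and a benzylic phosphonate should give the E-alkene. Cutting either flanking single bond would mean coupling at a neopentyl carbon or at a doubly ortho-substituted arene. Placing this step last keeps coumarin B and the styrene out of the photochemical step. The forward reaction must add a phosphonate carbanion to a hindered aldehyde without touching two lactones.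

**Coumarin B.** Phosphonate 32 goes back through bromide 31 and methyl ether 30 to hydroxycoumarin 29. Its pyranone is disconnected by a Pechmann condensation to 2-methylresorcinol 28, whose methyl group already stands between the two oxygens where the bridge carbon is needed.

**Pyranone of coumarin A.** In 27 the lactone C–O bond, C3=C4 and A4a–C4 are cut, through alcohol 26 and salicylaldehyde 24, to phenol 23, then with protecting groups restored to 22 and 21. This exposes ring A as a resorcinol whose oxygens are already told apart. The forward steps must formylate A4a and not A8, and must keep the C6 arm at the alcohol level until the lactone is made.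

**Ring A (key disconnection).** In 21 the bonds A4a–A5, A7–A8, A4a–A8a and A6–A7 are cut, leaving diazo enone 12 and siloxyalkyne 16. The C1–A6 bond is then not an aryl coupling at a hindered carbon. A6 is already attached to C1 as an alkene carbon of 12 and the arene is assembled around it. No stereocentre is involved, and the free A7 hydroxyl and silylated A8a oxygen emerge differentiated. The forward reaction is a Wolff rearrangement, [2+2] addition, 4π opening and 6π closure, and needs only the correct orientation of the [2+2].

**Siloxyalkyne.** 16 is cut at the C–O and O–Si bonds to ethyne 13, by oxidation of its acetylide to an ynolate and O-silylation.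

**Diazo enone.** 12 comes from methyl enone 10 by diazo transfer to the methyl group. The C=C of 10 is cut to aldehyde 9, made from alcohol 8. The forward sequence must carry the epimerisable 9 through quickly and without base.

**Telling the two arms apart.** 8 goes back to bis-silyl ether 7, alcohol 6 and aldehyde 5. The C6 arm arrives as an aldehyde, is reduced and capped with the more robust silyl group, and only then is the C1 arm released.

**Cyclohexene.** 5 is cut at C1–C6 and C4–C5 into diene 4 and methacrolein 1. The 1-substituent and the 3-methyl of 4 both direct the same regiochemistry, the quaternary centre forms by cycloaddition, and both stereocentres arise in one step. The forward reaction needs endo orientation of the formyl group and face selection by a chiral Lewis acid.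

**Diene.** 4 comes from dienol 3, dienoate 2 and again methacrolein 1, by olefination, reduction and silylation.

## Alternatives that were turned down

**Alternative 1:** Ireland–Claisen ring contraction.
- Disconnection: the C1–C6 bond, traced back to the C–O bond of a six-membered lactone.
- Key step: lactone A2, as its silyl ketene acetal, rearranges through the boat geometry that the ring enforces. C1–C6 forms, C2=C3 is placed, and acid A1 results. The carbinol centre of A2 would come from (R)-linalool A3.
- For: the chirality comes from the chiral pool, so there is no doubt about the sense of induction. Ring A arrives intact, and the boat transition state of an (E)-styryl lactone should place the aryl group cis to the carboxyl group, as required.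
- Against:
  - A3 must be rebuilt extensively to reach A2 (degradation of the prenyl end, addition of a propionate unit, arylation of the vinyl group).
  - The ketene acetal must be formed with strong base in the presence of a coumarin lactone, or the coumarin must be built afterwards, which gives up the main advantage.
  - A tertiary allylic carboxylate can ionise instead of rearranging.
  - The carboxyl group of A1 on a neopentyl carbon still has to be reduced and re-oxidised before the bridge can be made.
- Comparison: on certainty of absolute configuration and on having the arene in place it is as strong or stronger. The chosen strategy offers instead a shorter path to the stereodiad, no enolate chemistry near a coumarin, and ring A oxygens differentiated as they form.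

**Alternative 2:** Organocatalytic Robinson annulation.
- Disconnection: C5–C6 and C1=C2 of a cyclohexenone that maps onto C1–C6.
- Key step: formyl nitrile A5 adds to butenone A6 under a bifunctional amine–thiourea catalyst and the adduct condenses to enone A4.
- For: two bulk chemicals, no metal, and a catalytic quaternary centre. The nitrile is the smallest carbon substituent, so a later conjugate addition at C1 should enter cis to it, and C1 never sits next to a carbonyl.
- Against:
  - A5 is an enolised, self-condensing donor, and discrimination between the faces of its small planar enolate carries the whole absolute configuration.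
  - Only C6 is set. C1 then depends on a second, substrate-controlled addition next to the quaternary centre, where methyl and nitrile differ only modestly.
  - The C3 methyl, the reduction of the nitrile and all of ring A still remain.
- Comparison: on cost and on the stereochemical safety of C1 once set it is as strong or stronger, since the chosen route passes through the epimerisable aldehyde 9. The chosen strategy offers both stereocentres from one cycloaddition of a thoroughly explored class, with the relative configuration resting on the endo rule rather than on a small steric difference.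

**Alternative 3:** Desymmetrising ester-tethered Heck reaction.
- Disconnection: the C1–A6 bond, with a temporary ester between the C6 carboxyl and the A7 oxygen.
- Key step: aryl bromide A8 adds through palladium to one of two enantiotopic ring alkenes, and β-hydride elimination toward the methyl-bearing carbon gives lactone A7.
- For: the arene is brought in whole, the C1–aryl bond and both stereocentres form in one catalytic step, and the tether enforces the cis relation and already holds the A7 oxygen.
- Against:
  - A8 must be the cis-1,4-dimethyl isomer, and a Birch reductive alkylation does not control that remote relation.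
  - Aryl esters prefer the conformation that holds the arene away from the ring, and can themselves insert palladium at the acyl–oxygen bond.
  - High enantioselectivity from an aryl bromide needs halide abstraction.
  - A7 is a conjugated diene whose C4=C5 must be reduced without touching C2=C3, and the pyranone still has to be built.
- Comparison: in convergency at ring A it is stronger. The chosen strategy offers a precursor reached by routine steps and a key step that creates no stereocentre, so its failure modes affect yield but not stereochemical purity.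

Key step: step 11

Assumption: the sense of induction in step 4 follows the usual model for 2-substituted acroleins on the (S)-proline-derived oxazaborolidinium ion; if the antipode formed, the (R)-proline-derived catalyst would be used with no other change.

Abbreviations: TBS = tert-butyl(dimethyl)silyl; TIPS = tri(propan-2-yl)silyl; Cyx = the 3,6-dimethyl-6-(TIPS-oxymethyl)cyclohex-2-en-1-yl group with the configuration it has in 12.

## Route

Step 1
Reactants: 1 methacrolein (2-methylprop-2-enal)
Product: 2 ethyl (2E)-4-methylpenta-2,4-dienoate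
Conditions: Ph3P=CHCO2Et, CH2Cl2, 0 °C → rt
Reagents that add atoms: ethyl (triphenyl-λ5-phosphanylidene)acetate, CCOC(=O)C=P(c1ccccc1)(c1ccccc1)c1ccccc1
Why: Wittig olefination with a stabilised ylide, which adds to the aldehyde and should give the E-dienoate.

Step 2
Reactants: 2 ethyl (2E)-4-methylpenta-2,4-dienoate
Product: 3 (2E)-4-methylpenta-2,4-dien-1-ol
Conditions: i-Bu2AlH (2.2 equiv), CH2Cl2, −78 °C
Reagents that add atoms: none
Why: 1,2-reduction of a conjugated ester by an aluminium hydride at low temperature, which leaves the diene untouched.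

Step 3
Reactants: 3 (2E)-4-methylpenta-2,4-dien-1-ol
Product: 4 tert-butyl(dimethyl){[(2E)-4-methylpenta-2,4-dien-1-yl]oxy}silane
Conditions: TBSCl, imidazole, CH2Cl2, rt
Reagents that add atoms: tert-butyl(chloro)dimethylsilane, CC(C)(C)[Si](C)(C)Cl
Why: Standard silylation of a primary alcohol; the silyl ether is a weak Lewis base and should survive the Lewis acid of step 4.

Step 4
Reactants: 4 tert-butyl(dimethyl){[(2E)-4-methylpenta-2,4-dien-1-yl]oxy}silane; 1 methacrolein
Product: 5 (1S,2R)-2-({[tert-butyl(dimethyl)silyl]oxy}methyl)-1,4-dimethylcyclohex-3-ene-1-carbaldehyde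
Conditions: (S)-3,3-diphenyl-1-(2-methylphenyl)tetrahydro-1H,3H-pyrrolo[1,2-c][1,3,2]oxazaborole (10 mol %) activated with Tf2NH, CH2Cl2, −78 → −40 °C
Reagents that add atoms: none
Why: Catalytic enantioselective Diels–Alder reaction of a 2-substituted acrolein on a chiral oxazaborolidinium Lewis acid. The unsubstituted diene terminus (largest HOMO coefficient, reinforced by both the 1-substituent and the 3-methyl) bonds to the β-carbon of the enal, so only the 1,2/1,4 regioisomer should form. The endo orientation of the coordinated formyl group puts the CH2OTBS arm cis to CHO, and the catalyst screens one face of the s-trans enal, which sets C6 and, through the endo mode, C1.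

Step 5
Reactants: 5 (1S,2R)-2-({[tert-butyl(dimethyl)silyl]oxy}methyl)-1,4-dimethylcyclohex-3-ene-1-carbaldehyde
Product: 6 [(1S,2R)-2-({[tert-butyl(dimethyl)silyl]oxy}methyl)-1,4-dimethylcyclohex-3-en-1-yl]methanol
Conditions: NaBH4, MeOH, 0 °C
Reagents that add atoms: none
Why: Borohydride reduction of a non-enolisable aldehyde; neither the silyl ether nor the alkene is affected.

Step 6
Reactants: 6 [(1S,2R)-2-({[tert-butyl(dimethyl)silyl]oxy}methyl)-1,4-dimethylcyclohex-3-en-1-yl]methanol
Product: 7 tert-butyl(dimethyl){[(1R,6S)-3,6-dimethyl-6-({[tri(propan-2-yl)silyl]oxy}methyl)cyclohex-2-en-1-yl]methoxy}silane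
Conditions: i-Pr3SiOTf, 2,6-lutidine, CH2Cl2, 0 °C → rt
Reagents that add atoms: tri(propan-2-yl)silyl trifluoromethanesulfonate, CC(C)[Si](C(C)C)(C(C)C)OS(=O)(=O)C(F)(F)F
Why: Silylation of a neopentyl alcohol with a silyl triflate. TIPS is chosen because it outlasts the TBS group in acid, does not absorb the light of step 11, and later leaves together with the aryl TIPS ether.

Step 7
Reactants: 7 tert-butyl(dimethyl){[(1R,6S)-3,6-dimethyl-6-({[tri(propan-2-yl)silyl]oxy}methyl)cyclohex-2-en-1-yl]methoxy}silane
Product: 8 [(1R,6S)-3,6-dimethyl-6-({[tri(propan-2-yl)silyl]oxy}methyl)cyclohex-2-en-1-yl]methanol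
Conditions: pyridinium p-toluenesulfonate, MeOH, rt
Reagents that add atoms: none
Why: Acid-catalysed methanolysis of silyl ethers; the primary TBS ether should cleave well before the bulkier TIPS ether on the neopentyl oxygen, and the acid is too weak to move the ring alkene.

Step 8
Reactants: 8 [(1R,6S)-3,6-dimethyl-6-({[tri(propan-2-yl)silyl]oxy}methyl)cyclohex-2-en-1-yl]methanol
Product: 10 (3E)-4-[(1R,6S)-3,6-dimethyl-6-({[tri(propan-2-yl)silyl]oxy}methyl)cyclohex-2-en-1-yl]but-3-en-2-one, via aldehyde 9 (not isolated)
Conditions: Dess–Martin periodinane, NaHCO3, CH2Cl2, 0 °C → rt; then Ph3P=CHC(O)CH3, 40 °C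
Reagents that add atoms: 1-(triphenyl-λ5-phosphanylidene)propan-2-one, CC(=O)C=P(c1ccccc1)(c1ccccc1)c1ccccc1
Why: Dess–Martin oxidation followed in the same flask by Wittig olefination with a stabilised acyl ylide. The β,γ-unsaturated aldehyde 9 meets only a buffered medium and a nearly neutral ylide, so C1 should neither epimerise nor lose its alkene to conjugation, and the stabilised ylide should give the E-enone.

Step 9
Reactants: 10 (3E)-4-[(1R,6S)-3,6-dimethyl-6-({[tri(propan-2-yl)silyl]oxy}methyl)cyclohex-2-en-1-yl]but-3-en-2-one
Product: 12 (3E)-1-diazo-4-[(1R,6S)-3,6-dimethyl-6-({[tri(propan-2-yl)silyl]oxy}methyl)cyclohex-2-en-1-yl]but-3-en-2-one, via trifluoroacetyl diketone 11 (not isolated)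
Conditions: LiN(SiMe3)2, THF, −78 °C; CF3CO2CH2CF3, −78 °C; aq HCl work-up; then CH3SO2N3, Et3N, H2O, MeCN, rt
Reagents that add atoms: 2,2,2-trifluoroethyl trifluoroacetate, FC(F)(F)COC(=O)C(F)(F)F (trifluoroacetyl group of 11); methanesulfonyl azide, CS(=O)(=O)N=[N+]=[N-] (diazo nitrogen of 12)
Why: Detrifluoroacetylative diazo transfer. The kinetic enolate forms at the methyl group and not at the γ-position (C1), is acylated, and the activated diketone takes up the diazo group with loss of the trifluoroacetyl group. This avoids an enoyl chloride and diazomethane, which would add across the alkene.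

Step 10
Reactants: 13 ethyne
Product: 16 (ethynyloxy)tri(propan-2-yl)silane (triisopropylsiloxyethyne), via lithium acetylide 14 (not isolated), via lithium ethynolate 15 (not isolated)
Conditions: n-BuLi, THF, −78 °C; t-BuOOLi (from t-BuOOH and LiN(SiMe3)2), −78 → 0 °C; i-Pr3SiOTf, −78 → 0 °C
Reagents that add atoms: n-butyllithium, [Li]CCCC (lithium of 14 and 15); tert-butyl hydroperoxide, CC(C)(C)OO (oxygen); tri(propan-2-yl)silyl trifluoromethanesulfonate, CC(C)[Si](C(C)C)(C(C)C)OS(=O)(=O)C(F)(F)F
Why: Oxidation of a lithium acetylide by lithium tert-butyl peroxide gives the ynolate, which a bulky silyl triflate traps on oxygen; this is the established route to silyl ynol ethers, applied here to the parent acetylide.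

Step 11
Reactants: 12 (3E)-1-diazo-4-[(1R,6S)-3,6-dimethyl-6-({[tri(propan-2-yl)silyl]oxy}methyl)cyclohex-2-en-1-yl]but-3-en-2-one; 16 (ethynyloxy)tri(propan-2-yl)silane
Product: 21 2-[(1R,6S)-3,6-dimethyl-6-({[tri(propan-2-yl)silyl]oxy}methyl)cyclohex-2-en-1-yl]-5-{[tri(propan-2-yl)silyl]oxy}phenol, via vinylketene 17 (not isolated), via cyclobutenone 18 (not isolated), via dienylketene 19 (not isolated), via cyclohexadienone 20 (not isolated)
Conditions: 16 (2.5 equiv), ClCH2CH2Cl, hν (300 nm, Pyrex), rt; then 80 °C
Reagents that add atoms: none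
Why: Light removes the diazo nitrogen and the alkenyl group migrates (photochemical Wolff rearrangement), which forms A4a–A5 and gives vinylketene 17. The unsubstituted, nucleophilic carbon of the siloxyalkyne attacks the ketene carbon (the future A7) and the [2+2] adduct closes to cyclobutenone 18, forming A7–A8 and A4a–A8a. Conrotatory 4π opening gives dienylketene 19, whose thermal disrotatory 6π-electrocyclisation forms A6–A7 and closes the six-membered ring as dienone 20; tautomerisation gives phenol 21. The closest known reaction type is the Danheiser benzannulation in its photo-Wolff variant with silyl ynol ethers, which gives resorcinol monosilyl ethers. No stereocentre is created; the sp3 ring carbons of 18 and 20 are transient, and C1 is a spectator that is neither deprotonated nor ionised. The selectivity needed is the orientation of the [2+2]; the donor oxygen polarises the alkyne so that only its H-bearing carbon bonds to the ketene carbon, which places C1 ortho to the free hydroxyl and para to the silyloxy group. The ring alkene and the silyl ether are far poorer ketene partners than the electron-rich alkyne used in excess.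

Step 12
Reactants: 21 2-[(1R,6S)-3,6-dimethyl-6-({[tri(propan-2-yl)silyl]oxy}methyl)cyclohex-2-en-1-yl]-5-{[tri(propan-2-yl)silyl]oxy}phenol
Product: 22 {3-methoxy-4-[(1R,6S)-3,6-dimethyl-6-({[tri(propan-2-yl)silyl]oxy}methyl)cyclohex-2-en-1-yl]phenoxy}tri(propan-2-yl)silane
Conditions: MeI, K2CO3, acetone, 50 °C
Reagents that add atoms: iodomethane, CI
Why: Williamson methylation of the only free phenol (A7); the hindered aryl TIPS ether should survive carbonate in acetone.

Step 13
Reactants: 22 {3-methoxy-4-[(1R,6S)-3,6-dimethyl-6-({[tri(propan-2-yl)silyl]oxy}methyl)cyclohex-2-en-1-yl]phenoxy}tri(propan-2-yl)silane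
Product: 23 4-[(1R,6S)-6-(hydroxymethyl)-3,6-dimethylcyclohex-2-en-1-yl]-3-methoxyphenol
Conditions: Bu4NF, THF, rt → 50 °C
Reagents that add atoms: none
Why: Fluoride cleavage of both silicon–oxygen bonds, the aryl ether quickly and the neopentyl ether on warming.

Step 14
Reactants: 23 4-[(1R,6S)-6-(hydroxymethyl)-3,6-dimethylcyclohex-2-en-1-yl]-3-methoxyphenol
Product: 24 2-hydroxy-5-[(1R,6S)-6-(hydroxymethyl)-3,6-dimethylcyclohex-2-en-1-yl]-4-methoxybenzaldehyde
Conditions: MgCl2, Et3N, (CH2O)n, MeCN, reflux; aq HCl work-up
Reagents that add atoms: paraformaldehyde (formaldehyde), C=O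
Why: Magnesium phenoxide-directed ortho-formylation, in which a second formaldehyde takes the hydride. Of the two positions ortho to the hydroxyl, A8 is flanked by two oxygens and A4a is open and para to the methoxy group, so A4a should react; an aliphatic hydroxyl is tolerated.

Step 15
Reactants: 24 2-hydroxy-5-[(1R,6S)-6-(hydroxymethyl)-3,6-dimethylcyclohex-2-en-1-yl]-4-methoxybenzaldehyde
Product: 26 6-[(1R,6S)-6-(hydroxymethyl)-3,6-dimethylcyclohex-2-en-1-yl]-7-methoxy-2H-chromen-2-one, via cinnamate ester 25 (not isolated)
Conditions: Ph3P=CHCO2Et, PhNEt2, 210 °C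
Reagents that add atoms: ethyl (triphenyl-λ5-phosphanylidene)acetate, CCOC(=O)C=P(c1ccccc1)(c1ccccc1)c1ccccc1
Why: Wittig olefination of a salicylaldehyde, then thermal E/Z equilibration of the cinnamate and lactonisation of the Z isomer (the classical ylide route to coumarins). At this stage C6 carries no alkenyl group, so no 1,5-diene is exposed to the heat.

Step 16
Reactants: 26 6-[(1R,6S)-6-(hydroxymethyl)-3,6-dimethylcyclohex-2-en-1-yl]-7-methoxy-2H-chromen-2-one
Product: 27 (1S,2S)-2-(7-methoxy-2-oxo-2H-chromen-6-yl)-1,4-dimethylcyclohex-3-ene-1-carbaldehyde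
Conditions: Dess–Martin periodinane, NaHCO3, CH2Cl2, rt
Reagents that add atoms: none
Why: Dess–Martin oxidation of a neopentyl alcohol to an aldehyde with no α-hydrogen; the lactone and the alkene are inert to the reagent.

Step 17
Reactants: 28 2-methylbenzene-1,3-diol (2-methylresorcinol)
Product: 29 7-hydroxy-8-methyl-2H-chromen-2-one
Conditions: malic acid, conc. H2SO4, 110 °C
Reagents that add atoms: malic acid, OC(CC(O)=O)C(O)=O
Why: Pechmann condensation with formylacetic acid generated in the flask from malic acid; ring closure at the position ortho to one hydroxyl and para to the other leaves the methyl group at C8.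

Step 18
Reactants: 29 7-hydroxy-8-methyl-2H-chromen-2-one
Product: 30 7-methoxy-8-methyl-2H-chromen-2-one
Conditions: MeI, K2CO3, acetone, reflux
Reagents that add atoms: iodomethane, CI
Why: Williamson methylation of the phenol.

Step 19
Reactants: 30 7-methoxy-8-methyl-2H-chromen-2-one
Product: 31 8-(bromomethyl)-7-methoxy-2H-chromen-2-one
Conditions: NBS, AIBN, PhCF3, reflux
Reagents that add atoms: N-bromosuccinimide, BrN1C(=O)CCC1=O
Why: Wohl–Ziegler radical bromination at the only benzylic C–H position; radical conditions avoid ionic bromination of the pyranone alkene.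

Step 20
Reactants: 31 8-(bromomethyl)-7-methoxy-2H-chromen-2-one
Product: 32 diethyl [(7-methoxy-2-oxo-2H-chromen-8-yl)methyl]phosphonate
Conditions: P(OEt)3, 140 °C
Reagents that add atoms: triethyl phosphite, CCOP(OCC)OCC
Why: Michaelis–Arbuzov reaction of a benzylic bromide.

Step 21
Reactants: 27 (1S,2S)-2-(7-methoxy-2-oxo-2H-chromen-6-yl)-1,4-dimethylcyclohex-3-ene-1-carbaldehyde; 32 diethyl [(7-methoxy-2-oxo-2H-chromen-8-yl)methyl]phosphonate
Product: 33 7-methoxy-8-{(E)-2-[(1R,2R)-2-(7-methoxy-2-oxo-2H-chromen-6-yl)-1,4-dimethylcyclohex-3-en-1-yl]ethenyl}-2H-chromen-2-one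
Conditions: NaN(SiMe3)2, THF, −78 °C (anion of 32); then 27, −78 °C → rt
Reagents that add atoms: none
Why: Horner–Wadsworth–Emmons olefination with a benzylic phosphonate; the aldehyde cannot enolise, a non-nucleophilic amide base is used at low temperature to spare the lactones, and the bulky α-quaternary aldehyde should favour the E-alkene.

## Compound list

1 | 2-methylprop-2-enal (methacrolein) | CC(=C)C=O | starting material
2 | ethyl (2E)-4-methylpenta-2,4-dienoate | CCOC(=O)/C=C/C(C)=C | intermediate
3 | (2E)-4-methylpenta-2,4-dien-1-ol | OC/C=C/C(C)=C | intermediate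
4 | tert-butyl(dimethyl){[(2E)-4-methylpenta-2,4-dien-1-yl]oxy}silane | CC(=C)/C=C/CO[Si](C)(C)C(C)(C)C | intermediate
5 | (1S,2R)-2-({[tert-butyl(dimethyl)silyl]oxy}methyl)-1,4-dimethylcyclohex-3-ene-1-carbaldehyde | CC(C)(C)[Si](C)(C)OC[C@@H]1C=C(C)CC[C@]1(C)C=O | intermediate
6 | [(1S,2R)-2-({[tert-butyl(dimethyl)silyl]oxy}methyl)-1,4-dimethylcyclohex-3-en-1-yl]methanol | CC(C)(C)[Si](C)(C)OC[C@@H]1C=C(C)CC[C@]1(C)CO | intermediate
7 | tert-butyl(dimethyl){[(1R,6S)-3,6-dimethyl-6-({[tri(propan-2-yl)silyl]oxy}methyl)cyclohex-2-en-1-yl]methoxy}silane | CC(C)(C)[Si](C)(C)OC[C@@H]1C=C(C)CC[C@]1(C)CO[Si](C(C)C)(C(C)C)C(C)C | intermediate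
8 | [(1R,6S)-3,6-dimethyl-6-({[tri(propan-2-yl)silyl]oxy}methyl)cyclohex-2-en-1-yl]methanol | OC[C@@H]1C=C(C)CC[C@]1(C)CO[Si](C(C)C)(C(C)C)C(C)C | intermediate
9 | (1R,6S)-3,6-dimethyl-6-({[tri(propan-2-yl)silyl]oxy}methyl)cyclohex-2-ene-1-carbaldehyde | O=C[C@@H]1C=C(C)CC[C@]1(C)CO[Si](C(C)C)(C(C)C)C(C)C | intermediate
10 | (3E)-4-[(1R,6S)-3,6-dimethyl-6-({[tri(propan-2-yl)silyl]oxy}methyl)cyclohex-2-en-1-yl]but-3-en-2-one | CC(=O)/C=C/[C@@H]1C=C(C)CC[C@]1(C)CO[Si](C(C)C)(C(C)C)C(C)C | intermediate
11 | (5E)-1,1,1-trifluoro-6-Cyx-hex-5-ene-2,4-dione | FC(F)(F)C(=O)CC(=O)/C=C/[C@@H]1C=C(C)CC[C@]1(C)CO[Si](C(C)C)(C(C)C)C(C)C | intermediate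
12 | (3E)-1-diazo-4-[(1R,6S)-3,6-dimethyl-6-({[tri(propan-2-yl)silyl]oxy}methyl)cyclohex-2-en-1-yl]but-3-en-2-one | [N-]=[N+]=CC(=O)/C=C/[C@@H]1C=C(C)CC[C@]1(C)CO[Si](C(C)C)(C(C)C)C(C)C | intermediate
13 | ethyne | C#C | starting material
14 | lithium acetylide | [Li]C#C | intermediate
15 | lithium ethynolate | [Li+].[O-]C#C | intermediate
16 | (ethynyloxy)tri(propan-2-yl)silane | C#CO[Si](C(C)C)(C(C)C)C(C)C | intermediate
17 | (3E)-4-Cyx-buta-1,3-dien-1-one (vinylketene) | O=C=C/C=C/[C@@H]1C=C(C)CC[C@]1(C)CO[Si](C(C)C)(C(C)C)C(C)C | intermediate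
18 | 4-[(E)-2-Cyx-ethenyl]-3-(TIPS-oxy)cyclobut-2-en-1-one (ring sp3 centre unassigned) | O=C1C=C(O[Si](C(C)C)(C(C)C)C(C)C)C1/C=C/[C@@H]2C=C(C)CC[C@]2(C)CO[Si](C(C)C)(C(C)C)C(C)C | intermediate
19 | (3E,5E)-6-Cyx-3-(TIPS-oxy)hexa-1,3,5-trien-1-one (ketene and alkenyl groups cis on C3=C4) | O=C=C/C(O[Si](C(C)C)(C(C)C)C(C)C)=C\C=C\[C@@H]1C=C(C)CC[C@]1(C)CO[Si](C(C)C)(C(C)C)C(C)C | intermediate
20 | 6-Cyx-3-(TIPS-oxy)cyclohexa-2,4-dien-1-one (ring sp3 centre unassigned) | O=C1C=C(O[Si](C(C)C)(C(C)C)C(C)C)C=CC1[C@@H]2C=C(C)CC[C@]2(C)CO[Si](C(C)C)(C(C)C)C(C)C | intermediate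
21 | 2-[(1R,6S)-3,6-dimethyl-6-({[tri(propan-2-yl)silyl]oxy}methyl)cyclohex-2-en-1-yl]-5-{[tri(propan-2-yl)silyl]oxy}phenol | Oc1cc(O[Si](C(C)C)(C(C)C)C(C)C)ccc1[C@@H]1C=C(C)CC[C@]1(C)CO[Si](C(C)C)(C(C)C)C(C)C | intermediate
22 | {3-methoxy-4-[(1R,6S)-3,6-dimethyl-6-({[tri(propan-2-yl)silyl]oxy}methyl)cyclohex-2-en-1-yl]phenoxy}tri(propan-2-yl)silane | COc1cc(O[Si](C(C)C)(C(C)C)C(C)C)ccc1[C@@H]1C=C(C)CC[C@]1(C)CO[Si](C(C)C)(C(C)C)C(C)C | intermediate
23 | 4-[(1R,6S)-6-(hydroxymethyl)-3,6-dimethylcyclohex-2-en-1-yl]-3-methoxyphenol | COc1cc(O)ccc1[C@@H]1C=C(C)CC[C@]1(C)CO | intermediate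
24 | 2-hydroxy-5-[(1R,6S)-6-(hydroxymethyl)-3,6-dimethylcyclohex-2-en-1-yl]-4-methoxybenzaldehyde | COc1cc(O)c(C=O)cc1[C@@H]1C=C(C)CC[C@]1(C)CO | intermediate
25 | ethyl (2E)-3-{2-hydroxy-5-[(1R,6S)-6-(hydroxymethyl)-3,6-dimethylcyclohex-2-en-1-yl]-4-methoxyphenyl}prop-2-enoate | CCOC(=O)/C=C/c1cc([C@@H]2C=C(C)CC[C@]2(C)CO)c(OC)cc1O | intermediate
26 | 6-[(1R,6S)-6-(hydroxymethyl)-3,6-dimethylcyclohex-2-en-1-yl]-7-methoxy-2H-chromen-2-one | COc1cc2oc(=O)ccc2cc1[C@@H]1C=C(C)CC[C@]1(C)CO | intermediate
27 | (1S,2S)-2-(7-methoxy-2-oxo-2H-chromen-6-yl)-1,4-dimethylcyclohex-3-ene-1-carbaldehyde | COc1cc2oc(=O)ccc2cc1[C@@H]1C=C(C)CC[C@]1(C)C=O | intermediate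
28 | 2-methylbenzene-1,3-diol | Cc1c(O)cccc1O | starting material
29 | 7-hydroxy-8-methyl-2H-chromen-2-one | Cc1c(O)ccc2ccc(=O)oc12 | intermediate
30 | 7-methoxy-8-methyl-2H-chromen-2-one | COc1ccc2ccc(=O)oc2c1C | intermediate
31 | 8-(bromomethyl)-7-methoxy-2H-chromen-2-one | COc1ccc2ccc(=O)oc2c1CBr | intermediate
32 | diethyl [(7-methoxy-2-oxo-2H-chromen-8-yl)methyl]phosphonate | CCOP(=O)(OCC)Cc1c(OC)ccc2ccc(=O)oc12 | intermediate
33 | 7-methoxy-8-{(E)-2-[(1R,2R)-2-(7-methoxy-2-oxo-2H-chromen-6-yl)-1,4-dimethylcyclohex-3-en-1-yl]ethenyl}-2H-chromen-2-one | COc1cc2oc(=O)ccc2cc1[C@@H]1C=C(C)CC[C@]1(C)/C=C/c1c(OC)ccc2ccc(=O)oc12 | target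

## Step count and least certain steps

Total step count: 21. Longest linear sequence: 16 (steps 1–9, 11–16 and 21); steps 10 and 17–20 are side branches.

**Step 11 (key step).** The diazo enone is also an enone chromophore next to a skipped diene, so dimerisation, rearrangement of the C2=C3/C1/enone array, or carbene chemistry before migration can compete with the Wolff shift. The phenol product can add to a ketene, and the siloxyalkyne can isomerise to a silylketene on heating.
- Fallback: ring A is bought instead of built. It sets out from methacrolein 1 and rejoins at aldehyde 27.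
- The known 6-bromo-7-methoxy-2H-chromen-2-one F1 undergoes a Heck reaction with 2-methylbuta-1,3-diene (Pd(OAc)2, P(o-tol)3, Et3N, DMF) at its unsubstituted vinyl group to give 7-methoxy-6-[(1E)-3-methylbuta-1,3-dien-1-yl]-2H-chromen-2-one F2.
- F2 undergoes the oxazaborolidinium-catalysed Diels–Alder reaction of step 4 with 1 to give 27 directly. The price is a lactone carbonyl that competes for the catalyst.

**Step 4.** Face selection may be incomplete with this 1,3-disubstituted dienyl ether, some of the formyl-exo pathway may compete, and the strong Lewis acid may oligomerise the diene. Any exo isomer would be removed at the stage of 6.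
- Fallback: enantiopurity by resolution. It sets out from 4 and 1 and rejoins at 6.
- Me2AlCl-promoted cycloaddition gives the racemic endo aldehyde F3, and NaBH4 gives the racemic alcohol F4.
- Acylation with (1S)-camphanic chloride (Et3N, DMAP) gives two diastereomeric esters. The one derived from 6, camphanate F5, is separated by crystallisation or chromatography and cleaved with K2CO3 in MeOH to 6.

**Step 8.** The hindered aldehyde 9 may react slowly with the acyl ylide, which leaves time for epimerisation at C1 or migration of C2=C3 into conjugation.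
- Fallback: non-basic methylenation and cross-metathesis. It sets out from alcohol 8 and rejoins at enone 10.
- 8 is oxidised as before and the crude 9 is methylenated at once with Zn/CH2Br2/TiCl4 to the vinyl compound tri(propan-2-yl){[(1S,2R)-2-ethenyl-1,4-dimethylcyclohex-3-en-1-yl]methoxy}silane F6.
- Cross-metathesis of F6 with but-3-en-2-one under the Hoveyda–Grubbs second-generation catalyst gives 10; the trisubstituted ring alkene should not take part.

**Step 10.** Monolithium acetylide can disproportionate before oxygen transfer, the ynolate can be silylated on carbon, and the volatile product can isomerise to a silylketene on distillation.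
- Fallback: a fluoride-labile alkoxyethyne replaces 16. It sets out from diazo enone 12 and rejoins at 23.
- 2-(Trimethylsilyl)ethanol, KH and trichloroethene give the dichlorovinyl ether [2-{[(E)-1,2-dichloroethenyl]oxy}ethyl](trimethyl)silane F7, and n-BuLi (2.2 equiv) followed by a proton quench gives [2-(ethynyloxy)ethyl](trimethyl)silane F8.
- F8 replaces 16 in step 11 and gives the phenol 2-Cyx-5-[2-(trimethylsilyl)ethoxy]phenol F9. Methylation as in step 12 gives its methyl ether F10.
- Bu4NF in DMF at 80 °C removes the TIPS group and, by β-elimination, the 2-(trimethylsilyl)ethyl group, returning 23.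

**Step 21.** The benzylic phosphonate anion may add to C4 of a coumarin or open a lactone faster than it adds to the hindered neopentyl aldehyde.
- Fallback: a base-free coupling at the same alkene. It sets out from aldehyde 27 and rejoins at target 33.
- Zn/CH2Br2/TiCl4 methylenation of 27, which spares the lactone, gives 6-[(1R,6R)-6-ethenyl-3,6-dimethylcyclohex-2-en-1-yl]-7-methoxy-2H-chromen-2-one F11.
- A Heck reaction of F11 with the known 8-iodo-7-methoxy-2H-chromen-2-one F12 (Pd(OAc)2, P(o-tol)3, Et3N, DMF, 90 °C) gives 33. With no hydrogen on C6, β-hydride elimination can only give the E-styrene.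

## Further compounds

F1 | step 11 | 6-bromo-7-methoxy-2H-chromen-2-one | COc1cc2oc(=O)ccc2cc1Br
F2 | step 11 | 7-methoxy-6-[(1E)-3-methylbuta-1,3-dien-1-yl]-2H-chromen-2-one | COc1cc2oc(=O)ccc2cc1/C=C/C(C)=C
F3 | step 4 | racemic (1RS,2SR)-2-({[tert-butyl(dimethyl)silyl]oxy}methyl)-1,4-dimethylcyclohex-3-ene-1-carbaldehyde | CC(C)(C)[Si](C)(C)OC[C@@H]1C=C(C)CC[C@]1(C)C=O.CC(C)(C)[Si](C)(C)OC[C@H]1C=C(C)CC[C@@]1(C)C=O
F4 | step 4 | racemic [(1RS,2SR)-2-({[tert-butyl(dimethyl)silyl]oxy}methyl)-1,4-dimethylcyclohex-3-en-1-yl]methanol | CC(C)(C)[Si](C)(C)OC[C@@H]1C=C(C)CC[C@]1(C)CO.CC(C)(C)[Si](C)(C)OC[C@H]1C=C(C)CC[C@@]1(C)CO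
F5 | step 4 | [(1S,2R)-2-({[tert-butyl(dimethyl)silyl]oxy}methyl)-1,4-dimethylcyclohex-3-en-1-yl]methyl (1S,4R)-4,7,7-trimethyl-3-oxo-2-oxabicyclo[2.2.1]heptane-1-carboxylate | CC(C)(C)[Si](C)(C)OC[C@@H]1C=C(C)CC[C@]1(C)COC(=O)[C@@]12CC[C@@](C)(C(=O)O1)C2(C)C
F6 | step 8 | tri(propan-2-yl){[(1S,2R)-2-ethenyl-1,4-dimethylcyclohex-3-en-1-yl]methoxy}silane | C=C[C@@H]1C=C(C)CC[C@]1(C)CO[Si](C(C)C)(C(C)C)C(C)C
F7 | step 10 | [2-{[(E)-1,2-dichloroethenyl]oxy}ethyl](trimethyl)silane | Cl/C=C(/Cl)OCC[Si](C)(C)C
F8 | step 10 | [2-(ethynyloxy)ethyl](trimethyl)silane | C#COCC[Si](C)(C)C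
F9 | step 10 | 2-[(1R,6S)-3,6-dimethyl-6-({[tri(propan-2-yl)silyl]oxy}methyl)cyclohex-2-en-1-yl]-5-[2-(trimethylsilyl)ethoxy]phenol | Oc1cc(OCC[Si](C)(C)C)ccc1[C@@H]1C=C(C)CC[C@]1(C)CO[Si](C(C)C)(C(C)C)C(C)C
F10 | step 10 | {[(1S,2R)-2-{2-methoxy-4-[2-(trimethylsilyl)ethoxy]phenyl}-1,4-dimethylcyclohex-3-en-1-yl]methoxy}tri(propan-2-yl)silane | COc1cc(OCC[Si](C)(C)C)ccc1[C@@H]1C=C(C)CC[C@]1(C)CO[Si](C(C)C)(C(C)C)C(C)C
F11 | step 21 | 6-[(1R,6R)-6-ethenyl-3,6-dimethylcyclohex-2-en-1-yl]-7-methoxy-2H-chromen-2-one | COc1cc2oc(=O)ccc2cc1[C@@H]1C=C(C)CC[C@]1(C)C=C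
F12 | step 21 | 8-iodo-7-methoxy-2H-chromen-2-one | COc1ccc2ccc(=O)oc2c1I
A1 | alternative 1 | (1S,2S)-2-(7-methoxy-2-oxo-2H-chromen-6-yl)-1,4-dimethylcyclohex-3-ene-1-carboxylic acid | COc1cc2oc(=O)ccc2cc1[C@@H]1C=C(C)CC[C@]1(C)C(=O)O
A2 | alternative 1 | (6R)-3,6-dimethyl-6-[(E)-2-(7-methoxy-2-oxo-2H-chromen-6-yl)ethenyl]oxan-2-one (either C3 epimer) | CC1CC[C@](C)(/C=C/c2cc3ccc(=O)oc3cc2OC)OC1=O
A3 | alternative 1 | (3R)-3,7-dimethylocta-1,6-dien-3-ol ((R)-linalool) | CC(C)=CCC[C@](C)(C=C)O
A4 | alternative 2 | (1S)-1-methyl-4-oxocyclohex-2-ene-1-carbonitrile | O=C1CC[C@](C)(C#N)C=C1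
A5 | alternative 2 | 2-methyl-3-oxopropanenitrile | CC(C=O)C#N
A6 | alternative 2 | but-3-en-2-one | CC(=O)C=C
A7 | alternative 3 | (6aS,10aS)-3-(methoxymethoxy)-6a,9-dimethyl-6a,10a-dihydro-6H-benzo[c]chromen-6-one | O=C1Oc2cc(OCOC)ccc2[C@@H]2C=C(C)C=C[C@]12C
A8 | alternative 3 | 2-bromo-5-(methoxymethoxy)phenyl cis-1,4-dimethylcyclohexa-2,5-diene-1-carboxylate | C[C@H]1C=C[C@](C)(C(=O)Oc2cc(OCOC)ccc2Br)C=C1
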